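## Analysis of the target

Compound 24 is a 2,4-trans-4-arylflavan. Its chroman consists of a benzo ring (ring A) with one hydroxyl at C7 and an oxygen ring (ring C) that carries a 4-hydroxyphenyl group (ring B) at C2 and a 2,4,6-trihydroxyphenyl group (ring D) at C4; ring D bears the dodecanoyl chain at C3''. The only stereocentres are C2 (R) and C4 (S), in a 1,3-relationship across the C3 methylene group, with the two aryl groups on opposite faces of ring C. The molecule has five phenols, of which the acylated ring D is easily oxidised in base. The O1–C2 bond is a benzylic ether para to an oxygen donor and ionises under acid, which would scramble C2 or open ring C; C4–H is doubly benzylic, and the ketone sits between two hydroxyls. The synthesis is hard for two reasons: the trans 1,3-diaryl relation must be set in one absolute sense at carbons that have no neighbouring functional group, and two electron-rich rings (A and D) must be told apart when the acyl chain is attached to ring D alone. The strategy rests on one mapping: O1, C2, C3, C4, C4a and C8a are the ring atoms of a 4,6-diaryl δ-valerolactone, with C8a as the carbonyl carbon and C4a as the α-carbon. The other four carbons of ring A (C5 to C8), with their single oxygen at C7 meta to O1, correspond to a four-carbon methyl enone unit, so ring A can be grown onto a lactone that already holds both stereocentres and aromatised afterwards.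

## Retrosynthetic reasoning

24 from 23. The last disconnection cuts the five O–benzyl-type bonds (four benzyl ethers and one benzyl carbonate). All phenols are thereby masked by groups that fall in one neutral hydrogenolysis, which avoids acid at the O1–C2 bond and base at the free acylated ring D.

23 from 21 and 22. The C3''–C(=O) bond is cut. In 21 ring D is symmetric about its C1''–C4'' axis, so its two free positions are equivalent and acylation with dodecanoyl chloride 22 has no regiochemical choice within the ring. The ketone cannot be carried earlier, because an enolisable ketone would not survive the organocopper step or the base of the annulation.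

21 from 19 and 20. The O7–C bond is cut. Because ring A is made last, its hydroxyl in 19 is the only free phenol of the molecule. Capping it with benzyl chloroformate 20 gives the carbonate 21, which withdraws electron density from ring A, so that the acylation goes to ring D, and which is cleaved in the final hydrogenolysis.

19 from 16. No skeletal bond is cut; ring A is taken back by two hydrogen atoms to the vinylogous ester 16. The forward step has to dehydrogenate C5–C6 without touching the benzylic positions, after which tautomerisation gives the phenol.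

16 from 12 and 13 (the key disconnection). The bonds C4a–C5 and C8–C8a are cut. These are the two bonds that join ring A to the part of the molecule that holds C2 and C4, so cutting them removes ring A altogether. What remains is the monocyclic lactone 12, whose carbonyl carbon is C8a and whose α-carbon is C4a, and methyl vinyl ketone 13, which supplies C5 to C8 with the oxygen already at C7. The forward reaction has to alkylate the lactone enolate at carbon by conjugate addition, acylate the methyl ketone enolate with the lactone carbonyl, and close ring C again as the enol ether without breaking O1–C2. No stereocentre of lasting importance is formed.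

12 from 6 and 9. The C4–C1'' bond is cut. The diaryl cuprate 11, made from bromide 9 through the aryllithium 10, adds to the unsaturated lactone 6 anti to the aryl group at C6, so the existing stereocentre sets the new one, and the trans relation is fixed on a conformationally defined ring. Both aryl rings come from simple arenes.

9 from 7 and 8. The C–Br bond is cut. The bromide gives a site-defined aryl metal species by halogen–metal exchange; direct metalation of 7 would compete with deprotonation of the benzylic ether CH2 groups.

6 from 5, and 5 from 3 and 4. The ring alkene of 6 is cut by ring-closing metathesis, and the ester C–O bond of 5 leads back to alcohol 3 and acryloyl chloride 4. This is the shortest reliable way from a homoallylic alcohol to a 6-substituted unsaturated δ-lactone.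

3 from 1 and 2. The bond between the carbinol carbon (later C2) and the allyl CH2 (later C3) is cut. Reagent-controlled allyl transfer from borane 2 to aldehyde 1 sets the one stereocentre from which the other follows.

## Alternatives that were turned down

Alternative 1: The C2''–C3'' bond of ring D is cut, so that ring D is stored as a masked polyketide chain in the 2-pyrone A2, 3-[(2R,4S)-7-(benzyloxy)-2-[4-(benzyloxy)phenyl]chroman-4-yl]-4-hydroxy-6-(2-oxotridecyl)-2H-pyran-2-one. In the forward key step a magnesium alkoxide opens the pyrone ring of A2, and the methylene carbon between two ketones attacks the ester carbonyl in a Claisen condensation. Aromatisation then gives the acylphloroglucinol A1, 1-{3-[(2R,4S)-7-(benzyloxy)-2-[4-(benzyloxy)phenyl]chroman-4-yl]-2,4,6-trihydroxyphenyl}dodecan-1-one. In its favour, the acyl chain and the substitution pattern of ring D are formed together, so no electrophilic substitution is needed on a molecule with two electron-rich rings. On this point it is stronger than the chosen route, which depends on the selectivity of step 9. Only two benzyl groups remain to be removed from A1. Against it, A2 presupposes the finished 2,4-trans flavan with a carbon-linked pyrone at C4, so the two stereocentres, the real difficulty, are left to another strategy. Joining the pyrone to C4 with trans control is itself unsolved. The opened chain can also close by aldol modes or fall back to the pyrone, and the ester carbonyl that must be attacked sits next to the carbon bearing the bulky flavanyl group. The chosen strategy instead delivers the stereodefined core from simple materials and pays for the acyl group with one Friedel–Crafts reaction on a symmetric ring.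

Alternative 2: The bonds O1–C2 and C3–C4 of ring C are cut. A chiral phosphoric acid dehydrates the benzhydrol A4, [4-(benzyloxy)-2-hydroxyphenyl][2,4,6-tris(benzyloxy)phenyl]methanol, to the ortho-quinone methide A5, 3-(benzyloxy)-6-{[2,4,6-tris(benzyloxy)phenyl]methylidene}cyclohexa-2,4-dien-1-one. Hetero-Diels–Alder reaction of A5 with ethyl vinyl ether A6 gives the 2,4-cis acetal A3, (2S,4S)-7-(benzyloxy)-2-ethoxy-4-[2,4,6-tris(benzyloxy)phenyl]chroman. This route is clearly shorter and more convergent to the chroman than the chosen one: rings A and D are bought as aromatics, ring C and C4 are made in one catalytic asymmetric step, and no aromatisation is needed. The electron-rich alkene A6 is also a well-matched partner for the electron-poor heterodiene. Against it, A3 carries an ethoxy group where the target has ring B. The C2–aryl bond must then be made by substitution at the acetal carbon through an oxocarbenium ion, under Lewis acid and next to a very electron-rich C4 aryl group, and the C2 configuration would rest on 1,3-induction in a flattened ring that is not assured to give trans. A4 also ionises very easily because of its trioxygenated aryl group, so an uncatalysed racemic background reaction and self-condensation compete with the catalyst, and the twisted di-ortho-substituted aryl group of A5 makes facial control uncertain. A styrene-type dienophile in place of A6 would install ring B directly but would be expected to favour the 2,4-cis diaryl chroman, the wrong relative configuration. The chosen strategy is longer, but it sets both stereocentres by well-understood reagent and substrate control on a saturated lactone before ring A exists.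

Alternative 3: Both bonds to the ketone carbonyl are cut. A zerovalent palladium phosphine catalyst inserts into the C–I bond of the aryl iodide A8, (2R,4S)-7-(benzyloxy)-2-[4-(benzyloxy)phenyl]-4-[2,4,6-tris(benzyloxy)-3-iodophenyl]chroman. Carbon monoxide A10 then inserts into the aryl–palladium bond, and the alkylborane A9, 9-undecyl-9-borabicyclo[3.3.1]nonane, transfers its undecyl group. The product is the fully benzylated ketone A7, 1-{2,4,6-tris(benzyloxy)-3-[(2R,4S)-7-(benzyloxy)-2-[4-(benzyloxy)phenyl]chroman-4-yl]phenyl}dodecan-1-one. In its favour, the conditions are neutral to basic, with no Lewis acid near the benzyl ethers or the O1–C2 bond, so on mildness it is stronger than step 9 of the chosen route. The site of the ketone is fixed by the C–I bond, the chain is modular, and A7 would need only hydrogenolysis to reach the target. Against it, it addresses only the last two C–C bonds and leaves the flavan core and both stereocentres to another strategy. A8 must itself be made by electrophilic iodination of ring D in the presence of ring A, so the ring-selectivity question is moved, not removed. Oxidative addition into an electron-rich aryl iodide flanked by two benzyloxy groups should be slow, direct coupling of A9 with A8 before A10 is taken up and β-hydride elimination compete, and A10 is a toxic gas. It takes two steps for what the chosen route does in one. The chosen route spends its key step on building ring A, and by making ring A last it obtains a free C7 hydroxyl that can be turned into a deactivating carbonate before a single acylation.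

Key step: step 6

Assumption: compounds 1, 2 (as its commercial pentane solution), 4, 7, 8, 13, 20 and 22 are taken as commercially available; cis and trans refer to the two aryl groups on the six-membered oxygen ring.

## Route

Step 1
Reactants: 1 4-(benzyloxy)benzaldehyde; 2 (+)-B-allyldiisopinocampheylborane (the enantiomer derived from (−)-α-pinene)
Product: 3 (1R)-1-[4-(benzyloxy)phenyl]but-3-en-1-ol
Conditions: 2 (1 M in pentane), Et2O, −78 °C; then NaOH, H2O2, 0 → 25 °C
Reagents that add atoms: (+)-B-allyldiisopinocampheylborane (2), C=CCB([C@H]1C[C@H]2C[C@@H]([C@@H]1C)C2(C)C)[C@H]1C[C@H]2C[C@@H]([C@@H]1C)C2(C)C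
Why: Asymmetric allylboration through a chair six-membered transition state; the isopinocampheyl groups of this enantiomer of the reagent should direct the allyl group to the Re face of the aldehyde and so set the carbinol carbon (later C2) as R.

Step 2
Reactants: 3 (1R)-1-[4-(benzyloxy)phenyl]but-3-en-1-ol; 4 acryloyl chloride
Product: 5 (1R)-1-[4-(benzyloxy)phenyl]but-3-en-1-yl prop-2-enoate
Conditions: 4, Et3N, 4-(dimethylamino)pyridine (cat.), CH2Cl2, 0 °C
Reagents that add atoms: acryloyl chloride (4), C=CC(=O)Cl
Why: O-Acylation of a secondary alcohol under basic conditions, which do not ionise the para-alkoxybenzylic C–O bond; the stereocentre is not involved.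

Step 3
Reactants: 5 (1R)-1-[4-(benzyloxy)phenyl]but-3-en-1-yl prop-2-enoate
Product: 6 (6R)-6-[4-(benzyloxy)phenyl]-5,6-dihydro-2H-pyran-2-one
Conditions: second-generation Grubbs catalyst, (H2IMes)(PCy3)Cl2Ru=CHPh (5 mol%), CH2Cl2, 40 °C
Reagents that add atoms: none
Why: Ring-closing metathesis of the acrylate of a homoallylic alcohol gives the six-membered unsaturated lactone with loss of the two terminal CH2 groups; the stereocentre is untouched.

Step 4
Reactants: 7 1,3,5-tris(benzyloxy)benzene; 8 N-bromosuccinimide
Product: 9 2-bromo-1,3,5-tris(benzyloxy)benzene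
Conditions: 8 (1.0 equiv), CH2Cl2, −78 → 0 °C
Reagents that add atoms: N-bromosuccinimide (8), O=C1CCC(=O)N1Br
Why: Electrophilic aromatic bromination of a trialkoxybenzene whose three free positions are equivalent; one equivalent at low temperature should stop at the monobromide.

Step 5
Reactants: 9 2-bromo-1,3,5-tris(benzyloxy)benzene; 6 (6R)-6-[4-(benzyloxy)phenyl]-5,6-dihydro-2H-pyran-2-one
Product: 12 (4S,6R)-6-[4-(benzyloxy)phenyl]-4-[2,4,6-tris(benzyloxy)phenyl]tetrahydro-2H-pyran-2-one, via [2,4,6-tris(benzyloxy)phenyl]lithium 10 (not isolated), via lithium bis[2,4,6-tris(benzyloxy)phenyl]cuprate 11 (not isolated)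
Conditions: 9 (2.2 equiv), n-BuLi (2.2 equiv), THF, −78 °C; CuBr·SMe2 (1.1 equiv), −78 → −40 °C; then 6, −78 → −20 °C; aq. NH4Cl
Reagents that add atoms: 2-bromo-1,3,5-tris(benzyloxy)benzene (9), Brc1c(OCc2ccccc2)cc(OCc2ccccc2)cc1OCc1ccccc1
Why: Bromine–lithium exchange at −78 °C is faster than deprotonation of the benzylic ether CH2 groups, and two equivalents of 10 with CuBr·SMe2 give the diaryl cuprate 11. Conjugate addition of organocuprates to 6-substituted 5,6-dihydro-2H-pyran-2-ones is known; the aryl group should enter axially on the half-chair that holds the C6 aryl group pseudo-equatorial, that is anti to it, which sets C4 as S and gives the 4,6-trans lactone. The aryl group that is not transferred returns as 7 on work-up.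

Step 6
Reactants: 12 (4S,6R)-6-[4-(benzyloxy)phenyl]-4-[2,4,6-tris(benzyloxy)phenyl]tetrahydro-2H-pyran-2-one; 13 methyl vinyl ketone
Product: 16 (2R,4S)-2-[4-(benzyloxy)phenyl]-4-[2,4,6-tris(benzyloxy)phenyl]-2,3,4,4a,5,6-hexahydro-7H-chromen-7-one (both C4a epimers), via keto lactone 14 (not isolated), via hydroxy dione 15 (not isolated)
Conditions: KOt-Bu (1.2 equiv), THF/t-BuOH, −40 °C, 13 (1.05 equiv) added slowly, then 25 °C; AcOH; then pyridinium p-toluenesulfonate (cat.), 4 Å molecular sieves, CH2Cl2, 25 °C
Reagents that add atoms: methyl vinyl ketone (13), CC(=O)C=C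
Why: Proposed new method: tert-butoxide reversibly forms the lactone enolate at its only α-CH2 (C4a); this adds to 13 in a conjugate fashion on the face away from the C4 aryl group to give the enolate of keto lactone 14 (C4a–C5 bond), proton exchange through t-BuOH delivers the methyl ketone enolate, and its carbon (C8) attacks the lactone carbonyl (C8a) in a 6-exo-trig Claisen (Dieckmann-type) closure whose tetrahedral intermediate expels the C2 alkoxide to give dione 15, which is deprotonated at once and so pulls the equilibria forward. The closest known reaction types are the Michael–Claisen synthesis of cyclohexane-1,3-diones from ester-type enolates and enones (the dimedone synthesis) and the base-mediated cyclisation of δ-keto esters to cyclohexane-1,3-diones; what is new is that the ester is a lactone, so that the leaving alkoxide stays tethered. After neutralisation, the weak acid catalyst lets the C2 hydroxyl add to the C8a carbonyl (6-exo-trig) and the hemiketal lose water to the vinylogous ester, the intramolecular counterpart of the acid-catalysed enol ether formation of cyclohexane-1,3-diones with alcohols; the tether allows only C8a, not C7, to be reached. The O1–C2 bond is not broken at any stage (acyl–oxygen cleavage in the Claisen step, carbonyl addition in the closure), so C2 and C4 keep the configuration of 12 as long as the acid is too weak to ionise the benzylic C2–O bond. The only new stereocentre, C4a, is set by the substrate in the conjugate addition, is epimerisable and disappears in step 7, so it needs no control. The selectivities needed are regiochemical: alkylation at the single enolisable lactone carbon, cyclisation through the methyl and not the methylene enolate (the latter could only form a four-membered ring), and one conjugate addition only, which the slow addition of 13 at low temperature before warming for the Claisen step is meant to secure.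

Step 7
Reactants: 16 (2R,4S)-2-[4-(benzyloxy)phenyl]-4-[2,4,6-tris(benzyloxy)phenyl]-2,3,4,4a,5,6-hexahydro-7H-chromen-7-one
Product: 19 (2R,4S)-2-[4-(benzyloxy)phenyl]-4-[2,4,6-tris(benzyloxy)phenyl]chroman-7-ol, via 6-phenylselanyl ketone 17 (not isolated), via dienone 18 (not isolated)
Conditions: LiN(i-Pr)2, THF, −78 °C; PhSeBr, −78 °C; then m-CPBA (1.0 equiv), CH2Cl2, −78 °C; i-Pr2NH, → 25 °C
Reagents that add atoms: none
Why: Kinetic deprotonation of the vinylogous ester takes place at the α'-CH2 (C6) and the enolate is selenenylated there; oxidation at selenium and syn elimination of the selenoxide through C5–H give the cross-conjugated dienone 18, the keto tautomer of a phenol, which aromatises by loss of the C4a proton (selenoxide elimination, a known way to turn cyclohexenones into phenols). One equivalent of peracid at −78 °C should oxidise only selenium and the amine traps the selenenic acid; both C4a epimers converge, and C2 and C4 are not involved.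

Step 8
Reactants: 19 (2R,4S)-2-[4-(benzyloxy)phenyl]-4-[2,4,6-tris(benzyloxy)phenyl]chroman-7-ol; 20 benzyl chloroformate
Product: 21 benzyl (2R,4S)-2-[4-(benzyloxy)phenyl]-4-[2,4,6-tris(benzyloxy)phenyl]chroman-7-yl carbonate
Conditions: 20, pyridine, CH2Cl2, 0 °C
Reagents that add atoms: benzyl chloroformate (20), O=C(Cl)OCc1ccccc1
Why: O-Acylation of the only free phenol; the aryl carbonate makes ring A much less nucleophilic than an ether would and is cleaved by hydrogenolysis together with the benzyl ethers.

Step 9
Reactants: 21 benzyl (2R,4S)-2-[4-(benzyloxy)phenyl]-4-[2,4,6-tris(benzyloxy)phenyl]chroman-7-yl carbonate; 22 dodecanoyl chloride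
Product: 23 benzyl (2R,4S)-2-[4-(benzyloxy)phenyl]-4-[2,4,6-tris(benzyloxy)-3-dodecanoylphenyl]chroman-7-yl carbonate
Conditions: 22, SnCl4, 2,6-di-tert-butylpyridine, CH2Cl2, −78 → −20 °C
Reagents that add atoms: dodecanoyl chloride (22), CCCCCCCCCCCC(=O)Cl
Why: Friedel–Crafts acylation of a trialkoxyphenyl ring; the two free positions of ring D are equivalent by rotation about the C4–C1'' bond, ring D is by far the most electron-rich arene once ring A carries the carbonate, and the first acyl group deactivates the ring against a second. The hindered pyridine takes up the hydrogen chloride so that the O1–C2 bond is not exposed to protic acid.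

Step 10
Reactants: 23 benzyl (2R,4S)-2-[4-(benzyloxy)phenyl]-4-[2,4,6-tris(benzyloxy)-3-dodecanoylphenyl]chroman-7-yl carbonate
Product: 24 1-{3-[(2R,4S)-7-hydroxy-2-(4-hydroxyphenyl)chroman-4-yl]-2,4,6-trihydroxyphenyl}dodecan-1-one
Conditions: H2 (1 atm), Pd/C (10%), EtOAc/MeOH, 25 °C
Reagents that add atoms: none
Why: Hydrogenolysis of four benzyl ethers and of the benzyl carbonate, which then loses carbon dioxide; the cyclic benzylic ether O1–C2 and the chelated aryl ketone should react much more slowly, so the reaction is stopped when hydrogen uptake ends.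

## Compound list

1 | 4-(benzyloxy)benzaldehyde | O=Cc1ccc(OCc2ccccc2)cc1 | starting material
2 | (+)-B-allyldiisopinocampheylborane | C=CCB([C@H]1C[C@H]2C[C@@H]([C@@H]1C)C2(C)C)[C@H]1C[C@H]2C[C@@H]([C@@H]1C)C2(C)C | starting material
3 | (1R)-1-[4-(benzyloxy)phenyl]but-3-en-1-ol | C=CC[C@H](c1ccc(OCc2ccccc2)cc1)O | intermediate
4 | acryloyl chloride | C=CC(=O)Cl | starting material
5 | (1R)-1-[4-(benzyloxy)phenyl]but-3-en-1-yl prop-2-enoate | C=CC[C@H](c1ccc(OCc2ccccc2)cc1)OC(=O)C=C | intermediate
6 | (6R)-6-[4-(benzyloxy)phenyl]-5,6-dihydro-2H-pyran-2-one | O=C1C=CC[C@H](c2ccc(OCc3ccccc3)cc2)O1 | intermediate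
7 | 1,3,5-tris(benzyloxy)benzene | c1ccccc1COc1cc(OCc2ccccc2)cc(OCc2ccccc2)c1 | starting material
8 | N-bromosuccinimide | O=C1CCC(=O)N1Br | starting material
9 | 2-bromo-1,3,5-tris(benzyloxy)benzene | Brc1c(OCc2ccccc2)cc(OCc2ccccc2)cc1OCc1ccccc1 | intermediate
10 | [2,4,6-tris(benzyloxy)phenyl]lithium | [Li]c1c(OCc2ccccc2)cc(OCc2ccccc2)cc1OCc1ccccc1 | intermediate (formed in the flask, not isolated)
11 | lithium bis[2,4,6-tris(benzyloxy)phenyl]cuprate | [Li+].c1ccccc1COc1cc(OCc2ccccc2)cc(OCc2ccccc2)c1[Cu-]c1c(OCc2ccccc2)cc(OCc2ccccc2)cc1OCc1ccccc1 | intermediate (formed in the flask, not isolated)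
12 | (4S,6R)-6-[4-(benzyloxy)phenyl]-4-[2,4,6-tris(benzyloxy)phenyl]tetrahydro-2H-pyran-2-one | c1ccccc1COc1cc(OCc2ccccc2)c([C@H]2C[C@H](c3ccc(OCc4ccccc4)cc3)OC(=O)C2)c(OCc2ccccc2)c1 | intermediate
13 | methyl vinyl ketone | CC(=O)C=C | starting material
14 | (4S,6R)-6-[4-(benzyloxy)phenyl]-3-(3-oxobutyl)-4-[2,4,6-tris(benzyloxy)phenyl]tetrahydro-2H-pyran-2-one (C3 epimers) | c1ccccc1COc1cc(OCc2ccccc2)c([C@H]2C[C@H](c3ccc(OCc4ccccc4)cc3)OC(=O)C2CCC(C)=O)c(OCc2ccccc2)c1 | intermediate (formed in the flask, not isolated)
15 | 4-{(1S,3R)-3-[4-(benzyloxy)phenyl]-3-hydroxy-1-[2,4,6-tris(benzyloxy)phenyl]propyl}cyclohexane-1,3-dione (epimers at the ring carbon) | c1ccccc1COc1cc(OCc2ccccc2)c([C@H](C2CCC(=O)CC2=O)C[C@H](c3ccc(OCc4ccccc4)cc3)O)c(OCc2ccccc2)c1 | intermediate (formed in the flask, not isolated)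
16 | (2R,4S)-2-[4-(benzyloxy)phenyl]-4-[2,4,6-tris(benzyloxy)phenyl]-2,3,4,4a,5,6-hexahydro-7H-chromen-7-one (C4a epimers) | c1ccccc1COc1cc(OCc2ccccc2)c([C@H]2C[C@H](c3ccc(OCc4ccccc4)cc3)OC3=CC(=O)CCC32)c(OCc2ccccc2)c1 | intermediate
17 | (2R,4S)-2-[4-(benzyloxy)phenyl]-6-(phenylselanyl)-4-[2,4,6-tris(benzyloxy)phenyl]-2,3,4,4a,5,6-hexahydro-7H-chromen-7-one (C4a and C6 epimers) | c1ccccc1COc1cc(OCc2ccccc2)c([C@H]2C[C@H](c3ccc(OCc4ccccc4)cc3)OC3=CC(=O)C([Se]c4ccccc4)CC32)c(OCc2ccccc2)c1 | intermediate (formed in the flask, not isolated)
18 | (2R,4S)-2-[4-(benzyloxy)phenyl]-4-[2,4,6-tris(benzyloxy)phenyl]-2,3,4,4a-tetrahydro-7H-chromen-7-one (C4a epimers) | c1ccccc1COc1cc(OCc2ccccc2)c([C@H]2C[C@H](c3ccc(OCc4ccccc4)cc3)OC3=CC(=O)C=CC32)c(OCc2ccccc2)c1 | intermediate (formed in the flask, not isolated)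
19 | (2R,4S)-2-[4-(benzyloxy)phenyl]-4-[2,4,6-tris(benzyloxy)phenyl]chroman-7-ol | c1ccccc1COc1cc(OCc2ccccc2)c([C@H]2C[C@H](c3ccc(OCc4ccccc4)cc3)Oc3cc(O)ccc32)c(OCc2ccccc2)c1 | intermediate
20 | benzyl chloroformate | O=C(Cl)OCc1ccccc1 | starting material
21 | benzyl (2R,4S)-2-[4-(benzyloxy)phenyl]-4-[2,4,6-tris(benzyloxy)phenyl]chroman-7-yl carbonate | c1ccccc1COc1cc(OCc2ccccc2)c([C@H]2C[C@H](c3ccc(OCc4ccccc4)cc3)Oc3cc(OC(=O)OCc4ccccc4)ccc32)c(OCc2ccccc2)c1 | intermediate
22 | dodecanoyl chloride | CCCCCCCCCCCC(=O)Cl | starting material
23 | benzyl (2R,4S)-2-[4-(benzyloxy)phenyl]-4-[2,4,6-tris(benzyloxy)-3-dodecanoylphenyl]chroman-7-yl carbonate | CCCCCCCCCCCC(=O)c1c(OCc2ccccc2)cc(OCc2ccccc2)c([C@H]2C[C@H](c3ccc(OCc4ccccc4)cc3)Oc3cc(OC(=O)OCc4ccccc4)ccc32)c1OCc1ccccc1 | intermediate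
24 | 1-{3-[(2R,4S)-7-hydroxy-2-(4-hydroxyphenyl)chroman-4-yl]-2,4,6-trihydroxyphenyl}dodecan-1-one (CNP0293819.3) | CCCCCCCCCCCC(=O)c1c(O)cc(O)c([C@H]2C[C@H](c3ccc(O)cc3)Oc3cc(O)ccc32)c1O | target

## Step count and least certain steps

Total step count: 10. Longest linear sequence: 9 steps (1 → 3 → 5 → 6 → 12 → 16 → 19 → 21 → 23 → 24); the bromination of 7 (step 4) is the only step off this line.

Step 6 (key step, proposed new method). The most likely failure is base-induced oligomerisation of the enone, or a second conjugate addition by the dione enolate, outrunning the addition of a hindered lactone enolate that is present only in part. In the acid stage, ionisation of the para-alkoxybenzylic C2–O bond would erode the C2 configuration. The fallback uses known reactions in separate operations; it sets out from 12 and comes back to the route at 16, passing through 14 and 15, which are then isolated. 12 is converted with LiN(SiMe3)2 and Me3SiCl in THF at −78 °C into the trimethylsilyl ketene acetal F1. F1 adds to 13 in a Mukaiyama–Michael reaction with catalytic Sc(OTf)3 in CH2Cl2 at −78 °C to give the silyl enol ether F2, and dilute aqueous citric acid hydrolyses F2 to keto lactone 14. 14 is then cyclised with KOt-Bu in THF (the known Claisen closure of δ-keto esters to cyclohexane-1,3-diones) to 15 and closed to 16 with the same weak acid catalyst as in step 6.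

Step 9. The most likely failure is Lewis-acid-induced loss of benzyl groups next to the new ketone, with benzyl transfer onto the electron-rich rings, or ionisation of the C2–O bond; acylation of ring A is the lesser concern. The fallback sets out from 21 and comes back at 23. Vilsmeier–Haack formylation of 21 (POCl3, DMF, 0 → 25 °C, aqueous NaOAc work-up) gives the aldehyde F3. C11H23MgBr in THF at −78 °C, where the aldehyde reacts far faster than the aryl carbonate, gives the carbinol F4, and Dess–Martin periodinane in CH2Cl2 oxidises F4 to 23.

Step 5. The most likely failure is slow transfer of the di-ortho-substituted aryl group, so that the basic aryl metal species instead deprotonates 6 at C5 and opens the ring by elimination of the benzylic carboxylate, or adds to the carbonyl. The fallback sets out from 7 and 6 and comes back at 12. 7 is iodinated with N-iodosuccinimide in CH2Cl2 to 1,3,5-tris(benzyloxy)-2-iodobenzene F5. F5 is added to 6 in a reductive Heck reaction (Pd(OAc)2 cat., HCO2Na, Bu4NCl, DMF, 60 °C). Syn arylpalladation from the face away from the C6 aryl group, followed by hydride capture of the palladium enolate, should give the same trans lactone 12.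

Step 7. The most likely failures are electrophilic selenenylation of ring D, over-oxidation of the new phenol by selenium oxidants, or deprotonation at C4a in place of C6. The fallback sets out from 16 and comes back at 19. 16 is converted with LiN(i-Pr)2 and Me3SiCl in THF at −78 °C into the silyl dienol ether F6, and Saegusa–Ito oxidation with Pd(OAc)2 in MeCN at 25 °C gives dienone 18, which tautomerises to 19.

## Further compounds

F1 | step 6 | trimethyl{[(2R,4S)-2-[4-(benzyloxy)phenyl]-4-[2,4,6-tris(benzyloxy)phenyl]-3,4-dihydro-2H-pyran-6-yl]oxy}silane | c1ccccc1COc1cc(OCc2ccccc2)c([C@H]2C[C@H](c3ccc(OCc4ccccc4)cc3)OC(O[Si](C)(C)C)=C2)c(OCc2ccccc2)c1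
F2 | step 6 | (4S,6R)-6-[4-(benzyloxy)phenyl]-4-[2,4,6-tris(benzyloxy)phenyl]-3-{3-[(trimethylsilyl)oxy]but-2-en-1-yl}tetrahydro-2H-pyran-2-one (C3 epimers) | c1ccccc1COc1cc(OCc2ccccc2)c([C@H]2C[C@H](c3ccc(OCc4ccccc4)cc3)OC(=O)C2CC=C(C)O[Si](C)(C)C)c(OCc2ccccc2)c1
F3 | step 9 | benzyl (2R,4S)-2-[4-(benzyloxy)phenyl]-4-[2,4,6-tris(benzyloxy)-3-formylphenyl]chroman-7-yl carbonate | O=Cc1c(OCc2ccccc2)cc(OCc2ccccc2)c([C@H]2C[C@H](c3ccc(OCc4ccccc4)cc3)Oc3cc(OC(=O)OCc4ccccc4)ccc32)c1OCc1ccccc1
F4 | step 9 | benzyl (2R,4S)-2-[4-(benzyloxy)phenyl]-4-[2,4,6-tris(benzyloxy)-3-(1-hydroxydodecyl)phenyl]chroman-7-yl carbonate (carbinol epimers) | CCCCCCCCCCCC(O)c1c(OCc2ccccc2)cc(OCc2ccccc2)c([C@H]2C[C@H](c3ccc(OCc4ccccc4)cc3)Oc3cc(OC(=O)OCc4ccccc4)ccc32)c1OCc1ccccc1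
F5 | step 5 | 1,3,5-tris(benzyloxy)-2-iodobenzene | Ic1c(OCc2ccccc2)cc(OCc2ccccc2)cc1OCc1ccccc1
F6 | step 7 | trimethyl{[(2R,4S)-2-[4-(benzyloxy)phenyl]-4-[2,4,6-tris(benzyloxy)phenyl]-3,4,4a,5-tetrahydro-2H-chromen-7-yl]oxy}silane (C4a epimers) | c1ccccc1COc1cc(OCc2ccccc2)c([C@H]2C[C@H](c3ccc(OCc4ccccc4)cc3)OC3=CC(O[Si](C)(C)C)=CCC32)c(OCc2ccccc2)c1
A1 | alternative 1 | 1-{3-[(2R,4S)-7-(benzyloxy)-2-[4-(benzyloxy)phenyl]chroman-4-yl]-2,4,6-trihydroxyphenyl}dodecan-1-one | CCCCCCCCCCCC(=O)c1c(O)cc(O)c([C@H]2C[C@H](c3ccc(OCc4ccccc4)cc3)Oc3cc(OCc4ccccc4)ccc32)c1O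
A2 | alternative 1 | 3-[(2R,4S)-7-(benzyloxy)-2-[4-(benzyloxy)phenyl]chroman-4-yl]-4-hydroxy-6-(2-oxotridecyl)-2H-pyran-2-one | CCCCCCCCCCCC(=O)Cc1cc(O)c([C@H]2C[C@H](c3ccc(OCc4ccccc4)cc3)Oc3cc(OCc4ccccc4)ccc32)c(=O)o1
A3 | alternative 2 | (2S,4S)-7-(benzyloxy)-2-ethoxy-4-[2,4,6-tris(benzyloxy)phenyl]chroman (2,4-cis) | c1ccccc1COc1cc(OCc2ccccc2)c([C@H]2C[C@@H](OCC)Oc3cc(OCc4ccccc4)ccc32)c(OCc2ccccc2)c1
A4 | alternative 2 | [4-(benzyloxy)-2-hydroxyphenyl][2,4,6-tris(benzyloxy)phenyl]methanol (racemic) | OC(c1ccc(OCc2ccccc2)cc1O)c1c(OCc2ccccc2)cc(OCc2ccccc2)cc1OCc1ccccc1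
A5 | alternative 2 | 3-(benzyloxy)-6-{[2,4,6-tris(benzyloxy)phenyl]methylidene}cyclohexa-2,4-dien-1-one | O=C1C=C(OCc2ccccc2)C=CC1=Cc1c(OCc2ccccc2)cc(OCc2ccccc2)cc1OCc1ccccc1
A6 | alternative 2 | ethyl vinyl ether | C=COCC
A7 | alternative 3 | 1-{2,4,6-tris(benzyloxy)-3-[(2R,4S)-7-(benzyloxy)-2-[4-(benzyloxy)phenyl]chroman-4-yl]phenyl}dodecan-1-one | CCCCCCCCCCCC(=O)c1c(OCc2ccccc2)cc(OCc2ccccc2)c([C@H]2C[C@H](c3ccc(OCc4ccccc4)cc3)Oc3cc(OCc4ccccc4)ccc32)c1OCc1ccccc1
A8 | alternative 3 | (2R,4S)-7-(benzyloxy)-2-[4-(benzyloxy)phenyl]-4-[2,4,6-tris(benzyloxy)-3-iodophenyl]chroman | Ic1c(OCc2ccccc2)cc(OCc2ccccc2)c([C@H]2C[C@H](c3ccc(OCc4ccccc4)cc3)Oc3cc(OCc4ccccc4)ccc32)c1OCc1ccccc1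
A9 | alternative 3 | 9-undecyl-9-borabicyclo[3.3.1]nonane | CCCCCCCCCCCB1C2CCCC1CCC2
A10 | alternative 3 | carbon monoxide | [C-]#[O+]
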